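**Retrosynthetic overview** (azulene numbering: C3 = C(OH)iPr, C3a = ring-fusion CH, C4 = CH–O-acyl, C5 = CH2, C6=C7 = alkene, C8 = CH2, C8a = quaternary C)
1. Teferin comes from jaeschkeanadiol by late esterification of the 4-OH with acetyl-protected vanillic acid.
2. Jaeschkeanadiol comes from a hexahydroazulenone ester. The C3a–H/C4–O pair is the trace of a C3a=C4 alkene, C3(OH)iPr comes from a C3 ketone, and the C6 methyl comes from an ester.
3. Enabling feature: with C3a=C4 restored, the seven-membered ring is a cyclohepta-1,4-diene. C3a=C4 and C6=C7 are joined by the C5 methylene, and the C8–C8a bond lies opposite. This is the retron of a cis-divinylcyclopropane Cope rearrangement, and the C3 oxygen next to C3a lets the diene half be a plain 2-vinylcyclopentenone.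
4. The azulenone ester comes from 2-ethenyl-3-methylcyclopent-2-enone and methyl 2-diazobut-3-enoate. An enantioselective rhodium-carbenoid cyclopropanation/Cope sequence (formal [4+3]) makes C5–C6 and C8–C8a in one operation.
5. Ring order: the five-membered ring is bought, a transient cyclopropane follows, then the seven-membered ring. A temporary oxirane at C3a–C4 comes later.

Key step: step 3

Catalyst: Rh2(PTAD)4, dirhodium tetrakis[(1-adamantyl)(phthalimido)acetate], is used as the enantiomer that furnishes the (1S,2S) cyclopropane. Both catalyst enantiomers are sold.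

Step 1
Reactants: 1 methyl but-3-enoate
Product: 2 methyl 2-diazobut-3-enoate
Conditions: p-ABSA, DBU, MeCN, 0 °C; kept cold as a hexanes solution and used the same day
Reagents that add atoms: 4-acetamidobenzenesulfonyl azide (p-ABSA), CC(=O)Nc1ccc(cc1)S(=O)(=O)N=[N+]=[N-]
Why: Regitz diazo transfer, the usual entry to vinyldiazoacetates: DBU forms the dienolate of the β,γ-unsaturated ester, which takes up the diazo nitrogens at its α-carbon; no stereocentre is involved, and 2 is used at once because it slowly closes to a pyrazole.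

Step 2
Reactants: 3 2-bromo-3-methylcyclopent-2-en-1-one
Product: 4 2-ethenyl-3-methylcyclopent-2-en-1-one
Conditions: Bu3SnCH=CH2, Pd(PPh3)4 (5 mol %), BHT (trace), toluene, 100 °C
Reagents that add atoms: tributyl(vinyl)stannane, C=C[Sn](CCCC)(CCCC)CCCC
Why: Stille coupling of an α-bromoenone: zerovalent palladium inserts into the activated C(sp2)–Br bond, and vinyl transfer from tin with reductive elimination gives the cross-conjugated dienone without touching the ketone; no stereocentre is formed.

Step 3
Reactants: 2 methyl 2-diazobut-3-enoate; 4 2-ethenyl-3-methylcyclopent-2-en-1-one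
Product: 6 methyl (8aR)-8a-methyl-3-oxo-1,2,3,5,8,8a-hexahydroazulene-6-carboxylate, via cis-divinylcyclopropane 5 (not isolated)
Conditions: Rh2(PTAD)4 (1 mol %) of the appropriate hand, hexanes, 0 °C to rt, 2 (2 equiv) added over 3 h; then 70 °C in the same flask
Reagents that add atoms: none
Why: The donor/acceptor rhodium carbenoid from 2 cyclopropanates only the monosubstituted vinyl group of 4, because the tetrasubstituted, carbonyl-conjugated ring alkene is closed to it on steric and electronic grounds, and this fixes the orientation in which the ester-bearing carbon bonds to the CH2 terminus (C5–C6). The closest known reaction type is the enantioselective tandem cyclopropanation/Cope rearrangement (formal [4+3] cycloaddition) of vinyldiazoacetates with 1,3-dienes, including 1-vinyl-2-methylcycloalkenes that end as angular-methyl quaternary carbons. The three-membered ring closes by a concerted asynchronous [2+1] addition that places the cyclopentenyl group cis to the vinyl group, and the seven-membered ring closes by the [3,3] shift of 5 through the endo boat transition state, which breaks the bond between the two substituted cyclopropane carbons, makes C8–C8a and leaves both ring alkenes Z. The only stereocentre that remains, C8a, is controlled by the chiral carboxylate ligands, which set the (1S,2S) configuration of 5, and the boat geometry passes this on to (8aR). Because the ring methyl sits on the inner (Z) position of the reacting alkene, the Cope step should be slower than usual, hence the final heating, which is driven by release of cyclopropane strain and by the two conjugated carbonyl systems of 6. Slow addition of 2 in a non-polar solvent suppresses carbene dimerisation, pyrazole formation and attack at the vinylogous carbon or at the ketone oxygen.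

Step 4
Reactants: 6 methyl (8aR)-8a-methyl-3-oxo-1,2,3,5,8,8a-hexahydroazulene-6-carboxylate
Product: 7 methyl (3R,8aR)-3-hydroxy-8a-methyl-3-(propan-2-yl)-1,2,3,5,8,8a-hexahydroazulene-6-carboxylate
Conditions: iPrMgCl, anhydrous CeCl3, THF, −78 °C; aq NH4Cl
Reagents that add atoms: isopropylmagnesium chloride, CC(C)[Mg]Cl
Why: Organocerium 1,2-addition to a ketone: the weakly basic, oxophilic reagent suppresses enolisation, β-hydride reduction and 1,4-addition and leaves the less electrophilic enoate alone, and it should reach C3 from the face opposite the 8a-methyl, which stands perpendicular to the flat alkylidene-cyclopentanone unit, so the new 3-OH is cis to that methyl (3R).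

Step 5
Reactants: 7 methyl (3R,8aR)-3-hydroxy-8a-methyl-3-(propan-2-yl)-1,2,3,5,8,8a-hexahydroazulene-6-carboxylate
Product: 8 (3R,8aR)-6-(hydroxymethyl)-8a-methyl-3-(propan-2-yl)-1,2,3,5,8,8a-hexahydroazulen-3-ol
Conditions: iBu2AlH (3.5 equiv), CH2Cl2, −78 to 0 °C; Rochelle salt
Reagents that add atoms: none
Why: Standard iBu2AlH 1,2-reduction of an α,β-unsaturated ester to the allylic alcohol; the tertiary alkoxide only consumes one equivalent of hydride and no stereocentre changes.

Step 6
Reactants: 8 (3R,8aR)-6-(hydroxymethyl)-8a-methyl-3-(propan-2-yl)-1,2,3,5,8,8a-hexahydroazulen-3-ol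
Product: 10 (3R,8aR)-6,8a-dimethyl-3-(propan-2-yl)-1,2,3,5,8,8a-hexahydroazulen-3-ol, via allylic mesylate 9 (not isolated)
Conditions: MsCl, Et3N, THF, −40 °C; then LiEt3BH, −40 to 0 °C
Reagents that add atoms: methanesulfonyl chloride, CS(=O)(=O)Cl (its atoms are present in 9 only)
Why: Selective sulfonylation of the primary allylic hydroxyl (the tertiary one is inert at low temperature) followed by SN2 hydride displacement, a common two-stage deoxygenation that turns CH2OH into CH3 without allylic transposition; the stereocentres are untouched.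

Step 7
Reactants: 10 (3R,8aR)-6,8a-dimethyl-3-(propan-2-yl)-1,2,3,5,8,8a-hexahydroazulen-3-ol
Product: 11 (3R,3aS,4R,8aR)-3a,4-epoxy-6,8a-dimethyl-3-(propan-2-yl)-1,2,3,3a,4,5,8,8a-octahydroazulen-3-ol (oxirane on the face of the 3-OH and the 8a-methyl)
Conditions: VO(acac)2 (5 mol %), tBuOOH (decane), CH2Cl2, 0 °C to rt
Reagents that add atoms: tert-butyl hydroperoxide, CC(C)(C)OO
Why: Hydroxyl-directed vanadium-catalysed epoxidation of an allylic alcohol: the vanadium alkoxide of the 3-OH delivers oxygen to C3a=C4 on its own face and ignores the remote C6=C7 alkene, which sets the oxirane syn to the 3-OH (3aS,4R).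

Step 8
Reactants: 11 (3R,3aS,4R,8aR)-3a,4-epoxy-6,8a-dimethyl-3-(propan-2-yl)-1,2,3,3a,4,5,8,8a-octahydroazulen-3-ol
Product: 12 (3R,3aS,4R,8aR)-6,8a-dimethyl-3-(propan-2-yl)-1,2,3,3a,4,5,8,8a-octahydroazulene-3,4-diol (4-epi-jaeschkeanadiol)
Conditions: Cp2TiCl2 (20 mol %), Mn dust, 2,4,6-collidine·HCl, 1,4-cyclohexadiene, THF, rt
Reagents that add atoms: none
Why: Titanocene-catalysed reductive epoxide opening, known to turn trisubstituted 2,3-epoxy alcohols into 1,3-diols: trivalent titanium (Cp2TiCl) cleaves C3a–O homolytically to the tertiary radical while the C4–O bond keeps its configuration, and hydrogen-atom transfer should come from the face opposite the titanium alkoxide, the 3-oxygen and the 8a-methyl to give the trans fusion (3aS); any C3a epimer is corrected in step 9.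

Step 9
Reactants: 12 (3R,3aS,4R,8aR)-6,8a-dimethyl-3-(propan-2-yl)-1,2,3,3a,4,5,8,8a-octahydroazulene-3,4-diol
Product: 13 (3R,3aR,8aR)-3-hydroxy-6,8a-dimethyl-3-(propan-2-yl)-2,3,3a,5,8,8a-hexahydroazulen-4(1H)-one
Conditions: Dess–Martin periodinane, NaHCO3, CH2Cl2, 0 °C to rt; crude ketone with DBU (cat.), toluene, rt
Reagents that add atoms: none
Why: Dess–Martin oxidation touches only the secondary alcohol, and the base equilibrates the now enolisable C3a to the expected more stable epimer, in which acyl carbon C4 is trans to the isopropyl group on the five-membered ring and cis to the 3-OH that hydrogen-bonds to the ketone (trans fusion; the descriptor 3aR reflects a change of priorities only).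

Step 10
Reactants: 13 (3R,3aR,8aR)-3-hydroxy-6,8a-dimethyl-3-(propan-2-yl)-2,3,3a,5,8,8a-hexahydroazulen-4(1H)-one
Product: 14 (3R,3aS,4S,8aR)-6,8a-dimethyl-3-(propan-2-yl)-1,2,3,3a,4,5,8,8a-octahydroazulene-3,4-diol (jaeschkeanadiol)
Conditions: Me4NBH(OAc)3, MeCN/AcOH 1:1, −30 to −20 °C
Reagents that add atoms: none
Why: Evans–Saksena reduction of a β-hydroxy ketone: the 3-OH exchanges an acetate on boron and the hydride is delivered intramolecularly to the carbonyl face on the side of that hydroxyl, so the new 4-OH ends on the opposite face (4S, anti-1,3-diol).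

Step 11
Reactants: 14 jaeschkeanadiol; 15 4-acetoxy-3-methoxybenzoic acid
Product: 16 (3R,3aS,4S,8aR)-3-hydroxy-6,8a-dimethyl-3-(propan-2-yl)-1,2,3,3a,4,5,8,8a-octahydroazulen-4-yl 4-acetoxy-3-methoxybenzoate
Conditions: DCC, DMAP, toluene, 60 °C
Reagents that add atoms: none
Why: Steglich esterification: the acylpyridinium species acylates only the secondary 4-OH because the tertiary 3-OH is too hindered, and C4 keeps its configuration since its C–O bond is not touched.

Step 12
Reactants: 16 (3R,3aS,4S,8aR)-3-hydroxy-6,8a-dimethyl-3-(propan-2-yl)-1,2,3,3a,4,5,8,8a-octahydroazulen-4-yl 4-acetoxy-3-methoxybenzoate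
Product: 17 teferin, (3R,3aS,4S,8aR)-3-hydroxy-6,8a-dimethyl-3-(propan-2-yl)-1,2,3,3a,4,5,8,8a-octahydroazulen-4-yl 4-hydroxy-3-methoxybenzoate
Conditions: pyrrolidine, CH2Cl2, 0 °C to rt
Reagents that add atoms: none
Why: Aminolysis of the aryl acetate, an activated phenyl ester, should be far faster than attack on the hindered, electron-rich benzoate of a secondary alcohol, so only the phenol is set free and no stereocentre is affected.

**Compound list**
1 | methyl but-3-enoate | C=CCC(=O)OC | starting material
2 | methyl 2-diazobut-3-enoate | COC(=O)C(=[N+]=[N-])C=C | intermediate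
3 | 2-bromo-3-methylcyclopent-2-en-1-one | CC1=C(Br)C(=O)CC1 | starting material
4 | 2-ethenyl-3-methylcyclopent-2-en-1-one | C=CC1=C(C)CCC1=O | intermediate
5 | methyl (1S,2S)-1-ethenyl-2-(2-methyl-5-oxocyclopent-1-en-1-yl)cyclopropane-1-carboxylate | COC(=O)[C@]1(C=C)C[C@H]1C2=C(C)CCC2=O | intermediate
6 | methyl (8aR)-8a-methyl-3-oxo-1,2,3,5,8,8a-hexahydroazulene-6-carboxylate | COC(=O)C1=CC[C@@]2(C)CCC(=O)C2=CC1 | intermediate
7 | methyl (3R,8aR)-3-hydroxy-8a-methyl-3-(propan-2-yl)-1,2,3,5,8,8a-hexahydroazulene-6-carboxylate | COC(=O)C1=CC[C@@]2(C)CC[C@@](O)(C(C)C)C2=CC1 | intermediate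
8 | (3R,8aR)-6-(hydroxymethyl)-8a-methyl-3-(propan-2-yl)-1,2,3,5,8,8a-hexahydroazulen-3-ol | OCC1=CC[C@@]2(C)CC[C@@](O)(C(C)C)C2=CC1 | intermediate
9 | [(3R,8aR)-3-hydroxy-8a-methyl-3-(propan-2-yl)-1,2,3,5,8,8a-hexahydroazulen-6-yl]methyl methanesulfonate | CS(=O)(=O)OCC1=CC[C@@]2(C)CC[C@@](O)(C(C)C)C2=CC1 | intermediate
10 | (3R,8aR)-6,8a-dimethyl-3-(propan-2-yl)-1,2,3,5,8,8a-hexahydroazulen-3-ol | CC1=CC[C@@]2(C)CC[C@@](O)(C(C)C)C2=CC1 | intermediate
11 | (3R,3aS,4R,8aR)-3a,4-epoxy-6,8a-dimethyl-3-(propan-2-yl)-1,2,3,3a,4,5,8,8a-octahydroazulen-3-ol | CC1=CC[C@@]2(C)CC[C@@](O)(C(C)C)[C@]23O[C@@H]3C1 | intermediate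
12 | (3R,3aS,4R,8aR)-6,8a-dimethyl-3-(propan-2-yl)-1,2,3,3a,4,5,8,8a-octahydroazulene-3,4-diol | CC1=CC[C@@]2(C)CC[C@@](O)(C(C)C)[C@@H]2[C@H](O)C1 | intermediate
13 | (3R,3aR,8aR)-3-hydroxy-6,8a-dimethyl-3-(propan-2-yl)-2,3,3a,5,8,8a-hexahydroazulen-4(1H)-one | CC1=CC[C@@]2(C)CC[C@@](O)(C(C)C)[C@@H]2C(=O)C1 | intermediate
14 | jaeschkeanadiol, (3R,3aS,4S,8aR)-6,8a-dimethyl-3-(propan-2-yl)-1,2,3,3a,4,5,8,8a-octahydroazulene-3,4-diol | CC1=CC[C@@]2(C)CC[C@@](O)(C(C)C)[C@@H]2[C@@H](O)C1 | intermediate
15 | 4-acetoxy-3-methoxybenzoic acid | COc1cc(C(=O)O)ccc1OC(C)=O | starting material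
16 | O-acetylteferin | COc1cc(C(=O)O[C@H]2CC(C)=CC[C@@]3(C)CC[C@@](O)(C(C)C)[C@H]23)ccc1OC(C)=O | intermediate
17 | teferin | COc1cc(C(=O)O[C@H]2CC(C)=CC[C@@]3(C)CC[C@@](O)(C(C)C)[C@H]23)ccc1O | target

**Step count.** Total: 12 steps. Longest linear sequence: 11 steps (3 → 4 → 6 → 7 → 8 → 10 → 11 → 12 → 13 → 14 → 16 → 17; the branch from 1 is equally long).

**Steps most likely to fail**

Risk 1 (step 3). The cyclopropanation may be slow on the electron-poor cross-conjugated diene, the ketone oxygen may intercept the carbenoid, or face selection by the catalyst may be weak.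
- The fallback masks the ketone so that the diene becomes an ordinary electron-rich 1-vinylcyclopentene. It sets out from 3 and comes back at 6.
- Ketalisation of 3 (ethylene glycol, TsOH, benzene, water separator) gives 6-bromo-7-methyl-1,4-dioxaspiro[4.4]non-6-ene F1.
- Stille vinylation of this gives 6-ethenyl-7-methyl-1,4-dioxaspiro[4.4]non-6-ene F2.
- The rhodium-catalysed reaction of F2 with 2 passes through the ketal-bearing cis-divinylcyclopropane F3 to the ethylene ketal of 6 F4.
- PPTS in wet acetone then unmasks 6.

Risk 2 (step 4). Enolisation at the doubly activated C5 methylene or at C2, β-hydride transfer from the secondary organometallic, or conjugate addition at C4 may outrun 1,2-addition.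
- The fallback replaces the sp3 nucleophile by an sp2 one that has no transferable β-hydride on an sp3 carbon. It sets out from 6 and comes back at 7.
- Isopropenylmagnesium bromide with CeCl3 gives methyl (3R,8aR)-3-hydroxy-8a-methyl-3-(prop-1-en-2-yl)-1,2,3,5,8,8a-hexahydroazulene-6-carboxylate F5.
- The 1,1-disubstituted alkene of F5 is hydrogenated selectively with RhCl(PPh3)3 and H2 in benzene, which leaves the two trisubstituted ring alkenes alone and gives 7.

Risk 3 (step 8). The hindered tertiary radical may be quenched slowly, so loss of the neighbouring oxygen functions (deoxygenation back to an alkene) or hydrogen delivery to the wrong face may compete.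
- The fallback avoids the epoxide and the radical. It sets out from 7 and comes back at 13.
- While the ester still deactivates C6=C7, hydroboration–oxidation of 7 (BH3·THF, then NaBO3) places boron at C4. It gives the cis-fused diol ester F6, drawn for attack on the face of the 8a-methyl.
- iBu2AlH gives the triol F7.
- Selective mesylation of the primary hydroxyl gives the mesylate F8, which is reduced in the same flask with LiEt3BH to the cis-fused diol F9.
- Dess–Martin oxidation gives the cis-fused ketone F10, and DBU epimerises it at C3a to 13. The face chosen by the borane therefore does not matter.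

**Further compounds**
F1 | step 3 | 6-bromo-7-methyl-1,4-dioxaspiro[4.4]non-6-ene | CC1=C(Br)C2(CC1)OCCO2
F2 | step 3 | 6-ethenyl-7-methyl-1,4-dioxaspiro[4.4]non-6-ene | C=CC1=C(C)CCC12OCCO2
F3 | step 3 | ketal-bearing cis-divinylcyclopropane (ethylene ketal of 5) | COC(=O)[C@]1(C=C)C[C@H]1C2=C(C)CCC23OCCO3
F4 | step 3 | ethylene ketal of 6 | COC(=O)C1=CC[C@@]2(C)CCC3(OCCO3)C2=CC1
F5 | step 4 | methyl (3R,8aR)-3-hydroxy-8a-methyl-3-(prop-1-en-2-yl)-1,2,3,5,8,8a-hexahydroazulene-6-carboxylate | COC(=O)C1=CC[C@@]2(C)CC[C@@](O)(C(C)=C)C2=CC1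
F6 | step 8 | cis-fused diol ester (3a-H and 4-OH on the face of the 8a-methyl) | COC(=O)C1=CC[C@@]2(C)CC[C@@](O)(C(C)C)[C@H]2[C@H](O)C1
F7 | step 8 | cis-fused triol | OCC1=CC[C@@]2(C)CC[C@@](O)(C(C)C)[C@H]2[C@H](O)C1
F8 | step 8 | primary allylic mesylate of the triol | CS(=O)(=O)OCC1=CC[C@@]2(C)CC[C@@](O)(C(C)C)[C@H]2[C@H](O)C1
F9 | step 8 | cis-fused diol (3a,4-diepimer of 14) | CC1=CC[C@@]2(C)CC[C@@](O)(C(C)C)[C@H]2[C@H](O)C1
F10 | step 8 | cis-fused ketone (3a-epimer of 13) | CC1=CC[C@@]2(C)CC[C@@](O)(C(C)C)[C@H]2C(=O)C1
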